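**Plan**

- Numbering: decahydroquinoline N1, C2 (Me), C3 (O-acyl), C4, C4a, C5 (side chain C1'–C8', OH on C5'), C6–C8, C8a. Cuts, in order: the C3–O ester; N1–C2 and C3=C4 of ring B (enecarbamate from a methyl ketone, ketone from an olefination); C1'=C2' (cross-metathesis); C4a–C5 of ring A together with C2'–O (transannular Claisen); C5=C1' of the lactone (ring-closing metathesis); C7–C8 (Grignard coupling).
- Enabling feature: ring A carries C4 on C4a and C1' on C5 cis on neighbouring carbons. This is a cis-2-vinylcyclohexanecarboxylic acid (C4 = carboxyl carbon, C1'=C2' = vinyl), the retron of a Claisen ring contraction of the Z ten-membered lactone C4(=O)–C4a–C8a–C8–C7–C6–C5=C1'–C2'–O.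
- Forward: aspartate-derived open chain, then allyl ester, ten-membered lactone, ring A by contraction, side chain, ring B by cyclodehydration, C3–OH, ester, deprotection.
- Stereochemistry: C8a from L-aspartic acid; C4a and C5 in the contraction (Z alkene gives cis C4a/C5, an N–Li–O chelate gives cis C4a/C8a); C5' from (R)-1,2-epoxypentane; C2 and C3 by syn hydroboration on the face away from C8.

Key step: step 7

Assumption: N-Boc-L-aspartic acid 4-benzyl ester, but-3-enylmagnesium bromide (THF solution) and (2E,4E)-octa-2,4-dienoic acid are bought as such, and lepadin H is isolated as the free base.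

Step 1
Reactants: 1 (2S)-4-(benzyloxy)-2-[(tert-butoxycarbonyl)amino]-4-oxobutanoic acid (N-Boc-L-aspartic acid 4-benzyl ester)
Product: 3 benzyl (3S)-3-[(tert-butoxycarbonyl)amino]-4-hydroxybutanoate, via isobutyl carbonic anhydride 2 (not isolated)
Conditions: iBuOCOCl, N-methylmorpholine, THF, −15 °C; then NaBH4, H2O, 0 °C
Reagents that add atoms: none
Why: Mixed-anhydride activation of the free α-carboxyl followed by borohydride reduction is the standard chemoselective route from N-protected amino acids to amino alcohols, and the benzyl ester, the carbamate and the stereocentre are not touched.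

Step 2
Reactants: 3 benzyl (3S)-3-[(tert-butoxycarbonyl)amino]-4-hydroxybutanoate
Product: 4 benzyl (3S)-3-[(tert-butoxycarbonyl)amino]-4-iodobutanoate
Conditions: I2, PPh3, imidazole, CH2Cl2, 0 °C → rt
Reagents that add atoms: iodine, II
Why: Appel-type iodination of the primary alcohol is an SN2 displacement at CH2 that involves no stereocentre, and β-amino iodides of this type are isolable.

Step 3
Reactants: 4 benzyl (3S)-3-[(tert-butoxycarbonyl)amino]-4-iodobutanoate; 5 but-3-en-1-ylmagnesium bromide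
Product: 6 benzyl (3R)-3-[(tert-butoxycarbonyl)amino]oct-7-enoate
Conditions: 5 (2.5 equiv, slow addition), CuI (10 mol%), THF, −40 → −10 °C; then H2O
Reagents that add atoms: none
Why: Copper-catalysed alkyl–alkyl cross-coupling of a primary iodide with a Grignard reagent forms C7–C8; the first equivalent only deprotonates the carbamate, and even if the N-anion closes to the N-Boc aziridine, cuprate opening at its CH2 end gives the same product, C8a never being a reacting centre (the descriptor changes from S to R only through priorities).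

Step 4
Reactants: 6 benzyl (3R)-3-[(tert-butoxycarbonyl)amino]oct-7-enoate
Product: 7 (3R)-3-[(tert-butoxycarbonyl)amino]oct-7-enoic acid
Conditions: LiOH, THF/H2O (3:1), 0 °C → rt; then 1 M HCl to pH 3
Reagents that add atoms: lithium hydroxide (hydroxide oxygen), [Li+].[OH-]
Why: Saponification is used because hydrogenolysis would reduce the alkene, and N-Boc β-amino esters hydrolyse under LiOH without β-elimination.

Step 5
Reactants: 7 (3R)-3-[(tert-butoxycarbonyl)amino]oct-7-enoic acid
Product: 8 prop-2-en-1-yl (3R)-3-[(tert-butoxycarbonyl)amino]oct-7-enoate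
Conditions: allyl bromide, K2CO3, DMF, rt
Reagents that add atoms: allyl bromide, C=CCBr
Why: SN2 O-alkylation of the carboxylate installs C2' and C1', and the carbamate N–H is not alkylated by carbonate.

Step 6
Reactants: 8 prop-2-en-1-yl (3R)-3-[(tert-butoxycarbonyl)amino]oct-7-enoate
Product: 9 tert-butyl N-[(4R,8Z)-2-oxo-3,4,5,6,7,10-hexahydro-2H-oxecin-4-yl]carbamate
Conditions: second-generation Grubbs catalyst RuCl2(H2IMes)(PCy3)(=CHPh) (5 mol%), CH2Cl2 (0.001 M), 40 °C
Reagents that add atoms: none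
Why: Ring-closing metathesis of the two terminal alkenes at high dilution forms C5=C1'; the Z alkene is the less strained isomer of a ten-membered ring and should dominate under the equilibrating conditions of the NHC catalyst, the E isomer and cyclic dimer being removed by chromatography (AgNO3-impregnated silica if needed).

Step 7
Reactants: 9 tert-butyl N-[(4R,8Z)-2-oxo-3,4,5,6,7,10-hexahydro-2H-oxecin-4-yl]carbamate
Product: 12 (1S,2R,6R)-2-[(tert-butoxycarbonyl)amino]-6-ethenylcyclohexane-1-carboxylic acid, via dilithium chelated enolate 10 (not isolated), via dilithium carboxylate 11 (not isolated)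
Conditions: LiN(SiMe3)2 (2.5 equiv), THF, −78 °C; then −78 → 25 °C (to 45 °C if needed); then 1 M HCl, 0 °C
Reagents that add atoms: none
Why: Two equivalents of base give the N,O-dianion (carbamate nitrogen first, then C4a–H), in which β-elimination is shut off because the leaving group would be a carbamate dianion, and N–Li–O chelation holds C8a cis to the enolate oxygen, so that C4a=C4 is a trans double bond of the ten-membered ring. The [3,3] shift then joins C4a to C5 across the ring while C2'–O breaks; it is an ester-enolate Claisen rearrangement of the Ireland–Claisen family, closest in kind to the silyl ketene acetal ring contraction of macrocyclic alkenyl lactones and to the dianion Claisen rearrangement of β-hydroxy allyl esters. Ring A closes by transannular contraction (C4, O, C2' and C1' leave the ten-membered ring and a cyclohexane remains), through a chair-like array for this trans-enolate/cis-alkene pair. C4a/C5 cis: with the Z alkene the two termini can be bridged by C6–C8 only in geometries (chair with the trans enolate, boat with the cis enolate) that put C4 and C1' on the same face of ring A. C8a/C4a cis: the chelate keeps nitrogen in the enolate plane, so C8 and the C8a hydrogen flank it, and C5, which hangs on C8, must bond to the face that places the carbamate cis to the new carboxyl group; a non-chelated bis-silyl ketene acetal would instead turn the C8a hydrogen into the plane (allylic 1,3-strain) and favour the trans isomer, which is why no chlorosilane is added. The step needs Z geometry in 9 and an intact chelate, and both are provided by the substrate (purified Z lactone, carbamate N–H β to the ester carbonyl).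

Step 8
Reactants: 12 (1S,2R,6R)-2-[(tert-butoxycarbonyl)amino]-6-ethenylcyclohexane-1-carboxylic acid
Product: 14 tert-butyl N-[(1R,2S,3R)-3-ethenyl-2-(hydroxymethyl)cyclohexyl]carbamate, via isobutyl carbonic anhydride 13 (not isolated)
Conditions: iBuOCOCl, N-methylmorpholine, THF, −15 °C; then NaBH4, H2O, 0 °C
Reagents that add atoms: none
Why: Reduction of the acid through its mixed carbonic anhydride with NaBH4 leaves the vinyl group and the carbamate alone (borane would hydroborate the alkene) and touches no stereocentre.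

Step 9
Reactants: 15 (2R)-2-propyloxirane ((R)-1,2-epoxypentane)
Product: 16 (5R)-oct-1-en-5-ol
Conditions: allylmagnesium bromide, CuI (10 mol%), THF, −30 → 0 °C; then H2O
Reagents that add atoms: allylmagnesium bromide, C=CC[Mg]Br
Why: Copper-catalysed opening of the terminal epoxide by the allyl Grignard reagent occurs at the CH2 carbon, so the stereocentre is not attacked and the R configuration of C5' is carried over.

Step 10
Reactants: 16 (5R)-oct-1-en-5-ol
Product: 17 tert-butyl(dimethyl){[(5R)-oct-1-en-5-yl]oxy}silane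
Conditions: TBSCl, imidazole, DMF, rt
Reagents that add atoms: tert-butyl(chloro)dimethylsilane, CC(C)(C)[Si](C)(C)Cl
Why: Standard silylation of a secondary alcohol; the TBS ether should survive metathesis, oxidation, hydrogenation, hydroboration and acylation and fall in the final acid step.

Step 11
Reactants: 14 tert-butyl N-[(1R,2S,3R)-3-ethenyl-2-(hydroxymethyl)cyclohexyl]carbamate; 17 tert-butyl(dimethyl){[(5R)-oct-1-en-5-yl]oxy}silane
Product: 18 tert-butyl N-[(1R,2S,3R)-3-[(1E,5R)-5-{[tert-butyl(dimethyl)silyl]oxy}oct-1-en-1-yl]-2-(hydroxymethyl)cyclohexyl]carbamate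
Conditions: 17 (3 equiv), second-generation Hoveyda–Grubbs catalyst RuCl2(H2IMes)(=CH-C6H4-2-OiPr) (5 mol%), CH2Cl2, 40 °C
Reagents that add atoms: none
Why: Olefin cross-metathesis between the hindered ring vinyl group and an excess of the unhindered terminal alkene, whose homodimer re-enters the cycle, forms C1'=C2', and the E/Z ratio is irrelevant because the alkene is hydrogenated in step 14.

Step 12
Reactants: 18 tert-butyl N-[(1R,2S,3R)-3-[(1E,5R)-5-{[tert-butyl(dimethyl)silyl]oxy}oct-1-en-1-yl]-2-(hydroxymethyl)cyclohexyl]carbamate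
Product: 19 tert-butyl N-[(1R,2S,3R)-3-[(1E,5R)-5-{[tert-butyl(dimethyl)silyl]oxy}oct-1-en-1-yl]-2-formylcyclohexyl]carbamate
Conditions: Dess–Martin periodinane, NaHCO3, CH2Cl2, 0 °C → rt
Reagents that add atoms: none
Why: Dess–Martin oxidation of the primary alcohol under bicarbonate buffer does not epimerise α-branched aldehydes, and the aldehyde is used at once.

Step 13
Reactants: 19 tert-butyl N-[(1R,2S,3R)-3-[(1E,5R)-5-{[tert-butyl(dimethyl)silyl]oxy}oct-1-en-1-yl]-2-formylcyclohexyl]carbamate
Product: 20 tert-butyl N-[(1R,2S,3R)-3-[(1E,5R)-5-{[tert-butyl(dimethyl)silyl]oxy}oct-1-en-1-yl]-2-[(1E)-3-oxobut-1-en-1-yl]cyclohexyl]carbamate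
Conditions: (MeO)2P(O)CH2C(O)CH3, LiCl, iPr2NEt, MeCN, rt
Reagents that add atoms: dimethyl (2-oxopropyl)phosphonate, CC(=O)CP(=O)(OC)OC
Why: Horner–Wadsworth–Emmons olefination under Masamune–Roush conditions is mild enough to keep the all-cis C4a centre from epimerising and brings in C3, C2 and the C2 methyl group as an E enone.

Step 14
Reactants: 20 tert-butyl N-[(1R,2S,3R)-3-[(1E,5R)-5-{[tert-butyl(dimethyl)silyl]oxy}oct-1-en-1-yl]-2-[(1E)-3-oxobut-1-en-1-yl]cyclohexyl]carbamate
Product: 21 tert-butyl N-[(1R,2S,3S)-3-[(5R)-5-{[tert-butyl(dimethyl)silyl]oxy}octyl]-2-(3-oxobutyl)cyclohexyl]carbamate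
Conditions: H2 (1 atm), Pd/C (10%), EtOAc, rt
Reagents that add atoms: none
Why: Heterogeneous hydrogenation saturates the side-chain alkene and the enone C=C, while ketone, carbamate and silyl ether are inert under these conditions.

Step 15
Reactants: 21 tert-butyl N-[(1R,2S,3S)-3-[(5R)-5-{[tert-butyl(dimethyl)silyl]oxy}octyl]-2-(3-oxobutyl)cyclohexyl]carbamate
Product: 22 tert-butyl (4aS,5S,8aR)-5-[(5R)-5-{[tert-butyl(dimethyl)silyl]oxy}octyl]-2-methyl-4a,5,6,7,8,8a-hexahydroquinoline-1(4H)-carboxylate
Conditions: pyridinium p-toluenesulfonate (10 mol%), 4 Å molecular sieves, toluene, 80 °C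
Reagents that add atoms: none
Why: Acid-catalysed cyclodehydration of the N-Boc amino ketone through the hemiaminal and the N-acyliminium ion closes ring B (N1–C2), and under the equilibrating acid the endocyclic trisubstituted C2=C3 alkene is expected over the exocyclic methylene isomer.

Step 16
Reactants: 22 tert-butyl (4aS,5S,8aR)-5-[(5R)-5-{[tert-butyl(dimethyl)silyl]oxy}octyl]-2-methyl-4a,5,6,7,8,8a-hexahydroquinoline-1(4H)-carboxylate
Product: 24 tert-butyl (2S,3R,4aS,5S,8aR)-5-[(5R)-5-{[tert-butyl(dimethyl)silyl]oxy}octyl]-3-hydroxy-2-methyloctahydroquinoline-1(2H)-carboxylate, via C3 alkylborane 23 (not isolated)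
Conditions: BH3·THF, THF, 0 °C → rt; then NaOH, H2O2, 0 °C → rt
Reagents that add atoms: hydrogen peroxide, OO
Why: Brown hydroboration–oxidation of the enecarbamate puts boron on C3 (β to nitrogen, less substituted) and hydrogen on C2 in a syn addition from the face opposite the C8a–C8 bond, which allylic strain with the Boc group holds pseudoaxial, so the C2 methyl ends cis to C8 and trans to the C3 hydroxyl (2S,3R), the oxidation going with retention.

Step 17
Reactants: 24 tert-butyl (2S,3R,4aS,5S,8aR)-5-[(5R)-5-{[tert-butyl(dimethyl)silyl]oxy}octyl]-3-hydroxy-2-methyloctahydroquinoline-1(2H)-carboxylate; 25 (2E,4E)-octa-2,4-dienoic acid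
Product: 27 tert-butyl (2S,3R,4aS,5S,8aR)-5-[(5R)-5-{[tert-butyl(dimethyl)silyl]oxy}octyl]-2-methyl-3-{[(2E,4E)-octa-2,4-dienoyl]oxy}octahydroquinoline-1(2H)-carboxylate, via trichlorobenzoic mixed anhydride 26 (not isolated)
Conditions: 25, 2,4,6-trichlorobenzoyl chloride, Et3N, THF, rt; then 24, DMAP, toluene, rt → 40 °C
Reagents that add atoms: none
Why: Yamaguchi esterification through the mixed anhydride acylates the hindered secondary alcohol under DMAP catalysis without touching the carbamate or the silyl ether and should not isomerise the dienoate.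

Step 18
Reactants: 27 tert-butyl (2S,3R,4aS,5S,8aR)-5-[(5R)-5-{[tert-butyl(dimethyl)silyl]oxy}octyl]-2-methyl-3-{[(2E,4E)-octa-2,4-dienoyl]oxy}octahydroquinoline-1(2H)-carboxylate
Product: 29 (2S,3R,4aS,5S,8aR)-5-[(5R)-5-hydroxyoctyl]-2-methyldecahydroquinolin-3-yl (2E,4E)-octa-2,4-dienoate (lepadin H), via O-silylated amine 28 (not isolated)
Conditions: CF3CO2H/CH2Cl2 (1:3), 0 °C → rt; then H2O, rt; aq. NaHCO3
Reagents that add atoms: none
Why: Acidolysis removes the Boc group and, once water is added, the secondary TBS ether, while the dienoate ester is stable to acid and, being equatorial and anti to the N1–C2 bond in the stable chair, should not undergo O-to-N acyl transfer on neutralisation.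

**Compound list**

1 | (2S)-4-(benzyloxy)-2-[(tert-butoxycarbonyl)amino]-4-oxobutanoic acid (N-Boc-L-aspartic acid 4-benzyl ester) | CC(C)(C)OC(=O)N[C@@H](CC(=O)OCc1ccccc1)C(=O)O | starting material
2 | mixed anhydride of 1 with isobutyl hydrogen carbonate | CC(C)(C)OC(=O)N[C@@H](CC(=O)OCc1ccccc1)C(=O)OC(=O)OCC(C)C | intermediate
3 | benzyl (3S)-3-[(tert-butoxycarbonyl)amino]-4-hydroxybutanoate | CC(C)(C)OC(=O)N[C@@H](CC(=O)OCc1ccccc1)CO | intermediate
4 | benzyl (3S)-3-[(tert-butoxycarbonyl)amino]-4-iodobutanoate | CC(C)(C)OC(=O)N[C@@H](CC(=O)OCc1ccccc1)CI | intermediate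
5 | but-3-en-1-ylmagnesium bromide | C=CCC[Mg]Br | starting material
6 | benzyl (3R)-3-[(tert-butoxycarbonyl)amino]oct-7-enoate | CC(C)(C)OC(=O)N[C@@H](CC(=O)OCc1ccccc1)CCCC=C | intermediate
7 | (3R)-3-[(tert-butoxycarbonyl)amino]oct-7-enoic acid | CC(C)(C)OC(=O)N[C@@H](CC(=O)O)CCCC=C | intermediate
8 | prop-2-en-1-yl (3R)-3-[(tert-butoxycarbonyl)amino]oct-7-enoate | CC(C)(C)OC(=O)N[C@@H](CC(=O)OCC=C)CCCC=C | intermediate
9 | tert-butyl N-[(4R,8Z)-2-oxo-3,4,5,6,7,10-hexahydro-2H-oxecin-4-yl]carbamate | O=C1C[C@H](NC(=O)OC(C)(C)C)CCC/C=C\CO1 | intermediate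
10 | dilithium N,O-dianion of 9 (lithium carbamate and lithium enolate C4a=C4–O, enolate oxygen cis to C8a, Z alkene kept) | [Li+].[Li+].[O-]/C1=C\[C@H]([N-]C(=O)OC(C)(C)C)CCC/C=C\CO1 | intermediate
11 | dilithium (1S,2R,6R)-2-[(tert-butoxycarbonyl)azanidyl]-6-ethenylcyclohexane-1-carboxylate | [Li+].[Li+].[O-]C(=O)[C@H]1[C@@H](C=C)CCC[C@H]1[N-]C(=O)OC(C)(C)C | intermediate
12 | (1S,2R,6R)-2-[(tert-butoxycarbonyl)amino]-6-ethenylcyclohexane-1-carboxylic acid | OC(=O)[C@H]1[C@@H](C=C)CCC[C@H]1NC(=O)OC(C)(C)C | intermediate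
13 | mixed anhydride of 12 with isobutyl hydrogen carbonate | CC(C)COC(=O)OC(=O)[C@H]1[C@@H](C=C)CCC[C@H]1NC(=O)OC(C)(C)C | intermediate
14 | tert-butyl N-[(1R,2S,3R)-3-ethenyl-2-(hydroxymethyl)cyclohexyl]carbamate | OC[C@H]1[C@@H](C=C)CCC[C@H]1NC(=O)OC(C)(C)C | intermediate
15 | (2R)-2-propyloxirane ((R)-1,2-epoxypentane) | CCC[C@@H]1CO1 | starting material
16 | (5R)-oct-1-en-5-ol | C=CCC[C@H](O)CCC | intermediate
17 | tert-butyl(dimethyl){[(5R)-oct-1-en-5-yl]oxy}silane | C=CCC[C@H](O[Si](C)(C)C(C)(C)C)CCC | intermediate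
18 | tert-butyl N-[(1R,2S,3R)-3-[(1E,5R)-5-{[tert-butyl(dimethyl)silyl]oxy}oct-1-en-1-yl]-2-(hydroxymethyl)cyclohexyl]carbamate | OC[C@H]1[C@@H](/C=C/CC[C@H](O[Si](C)(C)C(C)(C)C)CCC)CCC[C@H]1NC(=O)OC(C)(C)C | intermediate
19 | tert-butyl N-[(1R,2S,3R)-3-[(1E,5R)-5-{[tert-butyl(dimethyl)silyl]oxy}oct-1-en-1-yl]-2-formylcyclohexyl]carbamate | O=C[C@H]1[C@@H](/C=C/CC[C@H](O[Si](C)(C)C(C)(C)C)CCC)CCC[C@H]1NC(=O)OC(C)(C)C | intermediate
20 | tert-butyl N-[(1R,2S,3R)-3-[(1E,5R)-5-{[tert-butyl(dimethyl)silyl]oxy}oct-1-en-1-yl]-2-[(1E)-3-oxobut-1-en-1-yl]cyclohexyl]carbamate | CC(=O)/C=C/[C@H]1[C@@H](/C=C/CC[C@H](O[Si](C)(C)C(C)(C)C)CCC)CCC[C@H]1NC(=O)OC(C)(C)C | intermediate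
21 | tert-butyl N-[(1R,2S,3S)-3-[(5R)-5-{[tert-butyl(dimethyl)silyl]oxy}octyl]-2-(3-oxobutyl)cyclohexyl]carbamate | CC(=O)CC[C@H]1[C@@H](CCCC[C@H](O[Si](C)(C)C(C)(C)C)CCC)CCC[C@H]1NC(=O)OC(C)(C)C | intermediate
22 | tert-butyl (4aS,5S,8aR)-5-[(5R)-5-{[tert-butyl(dimethyl)silyl]oxy}octyl]-2-methyl-4a,5,6,7,8,8a-hexahydroquinoline-1(4H)-carboxylate | CC1=CC[C@H]2[C@@H](CCCC[C@H](O[Si](C)(C)C(C)(C)C)CCC)CCC[C@H]2N1C(=O)OC(C)(C)C | intermediate
23 | tert-butyl (2S,3R,4aS,5S,8aR)-3-boranyl-5-[(5R)-5-{[tert-butyl(dimethyl)silyl]oxy}octyl]-2-methyloctahydroquinoline-1(2H)-carboxylate | B[C@@H]1C[C@H]2[C@@H](CCCC[C@H](O[Si](C)(C)C(C)(C)C)CCC)CCC[C@H]2N(C(=O)OC(C)(C)C)[C@H]1C | intermediate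
24 | tert-butyl (2S,3R,4aS,5S,8aR)-5-[(5R)-5-{[tert-butyl(dimethyl)silyl]oxy}octyl]-3-hydroxy-2-methyloctahydroquinoline-1(2H)-carboxylate | O[C@@H]1C[C@H]2[C@@H](CCCC[C@H](O[Si](C)(C)C(C)(C)C)CCC)CCC[C@H]2N(C(=O)OC(C)(C)C)[C@H]1C | intermediate
25 | (2E,4E)-octa-2,4-dienoic acid | CCC/C=C/C=C/C(=O)O | starting material
26 | (2E,4E)-octa-2,4-dienoic 2,4,6-trichlorobenzoic anhydride | CCC/C=C/C=C/C(=O)OC(=O)c1c(Cl)cc(Cl)cc1Cl | intermediate
27 | tert-butyl (2S,3R,4aS,5S,8aR)-5-[(5R)-5-{[tert-butyl(dimethyl)silyl]oxy}octyl]-2-methyl-3-{[(2E,4E)-octa-2,4-dienoyl]oxy}octahydroquinoline-1(2H)-carboxylate | CCC/C=C/C=C/C(=O)O[C@@H]1C[C@H]2[C@@H](CCCC[C@H](O[Si](C)(C)C(C)(C)C)CCC)CCC[C@H]2N(C(=O)OC(C)(C)C)[C@H]1C | intermediate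
28 | (2S,3R,4aS,5S,8aR)-5-[(5R)-5-{[tert-butyl(dimethyl)silyl]oxy}octyl]-2-methyldecahydroquinolin-3-yl (2E,4E)-octa-2,4-dienoate | CCC/C=C/C=C/C(=O)O[C@@H]1C[C@H]2[C@@H](CCCC[C@H](O[Si](C)(C)C(C)(C)C)CCC)CCC[C@H]2N[C@H]1C | intermediate
29 | (2S,3R,4aS,5S,8aR)-5-[(5R)-5-hydroxyoctyl]-2-methyldecahydroquinolin-3-yl (2E,4E)-octa-2,4-dienoate (lepadin H) | CCC/C=C/C=C/C(=O)O[C@@H]1C[C@H]2[C@@H](CCCC[C@H](O)CCC)CCC[C@H]2N[C@H]1C | target

**Step count and risks**

Total steps: 18. Longest linear sequence: 16 (steps 1–8 and 11–18); steps 9 and 10 make the side-chain alkene.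

Steps most likely to fail:

1. Step 7. What may go wrong: the N–Li–O chelate may open, so that C5 bonds to C4a on the face anti to nitrogen and the carbamate ends trans to the carboxyl group. The dianion may also fragment (ring opening to a ketene, loss of tert-butoxide from the lithiated carbamate) before it rearranges. Fallback, from 9 back to 12: coordinative control is replaced by a covalent tether. Lactone 9 is deprotonated twice as before and the dianion is closed with iPr2SiCl2 (THF, −78 → 0 °C) to the diisopropylsilylene-bridged ketene N,O-acetal F1. Its six-membered N–Si–O ring holds nitrogen in the ketene acetal plane without lithium, and it can be heated safely. Warming in toluene (60–80 °C) should then give, by the same [3,3] shift, the silylene-bridged silyl ester F2. Dilute aqueous HCl in THF cleaves both Si–O and Si–N bonds and returns 12.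

2. Step 6. What may go wrong: oligomerisation may outrun closure of the medium ring, and the alkene may form as an E/Z mixture that is hard to separate; only the Z lactone gives the cis C4a/C5 pair. Fallback, from 6 back to 9: the Z alkene is made first and the ring is closed at the ester. Ozonolysis of 6 (O3, CH2Cl2/MeOH, −78 °C; Me2S) should give benzyl (3R)-3-[(tert-butoxycarbonyl)amino]-7-oxoheptanoate F3. A salt-free Wittig reaction with the ylide from [2-(tert-butyldimethylsilyloxy)ethyl]triphenylphosphonium bromide (NaN(SiMe3)2, THF, −78 °C) should give benzyl (3R,7Z)-3-[(tert-butoxycarbonyl)amino]-9-{[tert-butyl(dimethyl)silyl]oxy}non-7-enoate F4. Bu4NF should free benzyl (3R,7Z)-3-[(tert-butoxycarbonyl)amino]-9-hydroxynon-7-enoate F5, and LiOH the seco acid (3R,7Z)-3-[(tert-butoxycarbonyl)amino]-9-hydroxynon-7-enoic acid F6. Yamaguchi macrolactonisation of F6 (2,4,6-trichlorobenzoyl chloride, Et3N, THF; slow addition to DMAP in toluene at high dilution) closes the ten-membered ring to 9 with the alkene geometry already fixed.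

3. Step 15. What may go wrong: the Boc group may be lost under the acid and heat needed for dehydration, or the reaction may stall at the open ketone or the exocyclic alkene. Fallback, from 21 back to 22: ring closure and carbamate formation are separated. Selective cleavage of the Boc group of 21 with Me3SiOTf/2,6-lutidine (CH2Cl2, 0 °C; then MeOH), which spares the TBS ether, frees the amine. The amine should condense at once with the ketone to the cyclic imine (4aS,5S,8aR)-5-[(5R)-5-{[tert-butyl(dimethyl)silyl]oxy}octyl]-2-methyl-3,4,4a,5,6,7,8,8a-octahydroquinoline F7. N-Acylation of F7 with Boc2O (Et3N, DMAP, toluene, 60 °C) with loss of the C3 proton gives the endocyclic enecarbamate 22.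

**Further compounds**

F1 | step 7 | diisopropylsilylene-bridged ketene N,O-acetal of 9 (carbamate nitrogen and enolate oxygen joined by SiiPr2 in a 1,3,2-oxazasiline ring fused to the Z oxecine) | CC(C)[Si]1(C(C)C)OC2=C[C@@H](CCC/C=C\CO2)N1C(=O)OC(C)(C)C
F2 | step 7 | diisopropylsilylene-bridged silyl ester of 12 (carboxylate oxygen and carbamate nitrogen joined by SiiPr2; 4aS,5R,8aR ring-fused 1,3,2-oxazasilinan-6-one) | CC(C)[Si]1(C(C)C)OC(=O)[C@H]2[C@@H](C=C)CCC[C@H]2N1C(=O)OC(C)(C)C
F3 | step 6 | benzyl (3R)-3-[(tert-butoxycarbonyl)amino]-7-oxoheptanoate | CC(C)(C)OC(=O)N[C@@H](CC(=O)OCc1ccccc1)CCCC=O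
F4 | step 6 | benzyl (3R,7Z)-3-[(tert-butoxycarbonyl)amino]-9-{[tert-butyl(dimethyl)silyl]oxy}non-7-enoate | CC(C)(C)OC(=O)N[C@@H](CC(=O)OCc1ccccc1)CCC/C=C\CO[Si](C)(C)C(C)(C)C
F5 | step 6 | benzyl (3R,7Z)-3-[(tert-butoxycarbonyl)amino]-9-hydroxynon-7-enoate | CC(C)(C)OC(=O)N[C@@H](CC(=O)OCc1ccccc1)CCC/C=C\CO
F6 | step 6 | (3R,7Z)-3-[(tert-butoxycarbonyl)amino]-9-hydroxynon-7-enoic acid | CC(C)(C)OC(=O)N[C@@H](CC(=O)O)CCC/C=C\CO
F7 | step 15 | (4aS,5S,8aR)-5-[(5R)-5-{[tert-butyl(dimethyl)silyl]oxy}octyl]-2-methyl-3,4,4a,5,6,7,8,8a-octahydroquinoline | CC=1CC[C@H]2[C@@H](CCCC[C@H](O[Si](C)(C)C(C)(C)C)CCC)CCC[C@H]2N=1
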